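## Retrosynthetic overview

1. Target 30 ⇒ ten-membered carbocyclic alcohol 25 + (2R,3R)-epoxyangelic acid 17 (late ester bond at O8 after a silyl exchange between O8 and O9).
2. 25 ⇒ seco iodo-aldehyde 23: the ten-membered ring is closed at C9–C10 by a Nozaki–Hiyama–Kishi macrocyclisation, which also creates the C9 carbinol.
3. 23 ⇒ cis-α-methylene-γ-butyrolactone 20 ⇒ enal 6 (fragment A) + allyl bromide 13 (fragment B): an indium Barbier allylation/lactonisation forms C6–C7 and the lactone.
4. 6 comes from geranyl acetate (Z-iodoalkene by Stork–Zhao olefination); 13 from L-ascorbic acid via L-glyceraldehyde acetonide and a Morita–Baylis–Hillman reaction; 17 from angelic acid by Sharpless epoxidation.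
5. Ring order: epoxide (step 12, carried in with 17), lactone (step 14), ten-membered ring (step 18).

Assumption: the SMILES is taken literally (cis-fused lactone, C6 S, C7 S, C8 R, C9 R, 4E, 1(10)Z, (2R,3R)-epoxyangelate); locants are germacranolide-type: C6 lactone carbinol, C7 ring fusion, C8 ester carbon, C9 carbinol, C10=C1 Z-olefin, C4=C5 E-olefin, C11=C13 methylene, C12 lactone carbonyl.

## Fragment A

Step 1
Reactants: 1 geranyl acetate
Product: 2 (2E)-5-(3,3-dimethyloxiran-2-yl)-3-methylpent-2-en-1-yl acetate (racemic epoxide)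
Conditions: mCPBA (1.05 equiv), NaHCO3, CH2Cl2, 0 °C
Reagents that add atoms: 3-chloroperoxybenzoic acid, OOC(=O)c1cccc(Cl)c1
Why: Prilezhaev epoxidation is selective for the electron-rich distal olefin because the 2,3-olefin is deactivated by the allylic acetate; the racemic epoxide centre is excised in step 2.

Step 2
Reactants: 2 epoxide
Product: 3 (2E)-3-methyl-6-oxohex-2-en-1-yl acetate
Conditions: H5IO6, THF/Et2O, 0 °C
Reagents that add atoms: none
Why: Periodic acid opens the epoxide and cleaves the resulting glycol (Malaprade-type cleavage) to the aldehyde and acetone without touching the E-olefin or the acetate.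

Step 3
Reactants: 3 aldehyde
Product: 4 (2E,6Z)-7-iodo-3-methylocta-2,6-dien-1-yl acetate
Conditions: EtPPh3I, n-BuLi, THF, rt; I2, −78 °C; NaN(SiMe3)2, −20 °C; then 3, −78 → −20 °C
Reagents that add atoms: ethyltriphenylphosphonium iodide, CC[P+](c1ccccc1)(c1ccccc1)c1ccccc1.[I-]; iodine, II
Why: Stork–Zhao Wittig olefination with the non-stabilised α-iodoethylidene ylide proceeds through the kinetic cis-oxaphosphetane and gives the (Z)-2-iodoalk-2-ene (iodine cis to the chain), which is the future C1=C10 geometry.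

Step 4
Reactants: 4 iodo-dienyl acetate
Product: 5 (2E,6Z)-7-iodo-3-methylocta-2,6-dien-1-ol
Conditions: K2CO3 (cat.), MeOH, 0 °C → rt
Reagents that add atoms: none
Why: Base-catalysed transesterification (methanolysis) removes the acetate; the alkenyl iodide is inert.

Step 5
Reactants: 5 allylic alcohol
Product: 6 (2E,6Z)-7-iodo-3-methylocta-2,6-dienal (fragment A)
Conditions: MnO2 (activated, excess), CH2Cl2, rt
Reagents that add atoms: none
Why: MnO2 allylic oxidation stops at the enal and does not scramble either olefin geometry.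

## Fragment B

Step 6
Reactants: 7 L-ascorbic acid
Product: 8 L-gulono-1,4-lactone
Conditions: H2 (3.5 bar), 10% Pd/C, H2O, 50 °C
Reagents that add atoms: none
Why: Heterogeneous catalytic hydrogenation adds H2 cis from the face opposite the side chain; the two new centres are excised in step 8, while C5 (future C8) comes from the chiral pool.

Step 7
Reactants: 8 L-gulono-1,4-lactone
Product: 9 5,6-O-isopropylidene-L-gulono-1,4-lactone
Conditions: 2-methoxypropene, p-TsOH (cat.), DMF, 0 °C → rt
Reagents that add atoms: 2-methoxypropene, COC(C)=C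
Why: Kinetic acetalisation with the enol ether protects the terminal 5,6-diol and leaves the 2,3-diol free for cleavage.

Step 8
Reactants: 9 lactone acetonide
Product: 10 (4S)-2,2-dimethyl-1,3-dioxolane-4-carbaldehyde (L-glyceraldehyde acetonide)
Conditions: NaIO4 (2 equiv), H2O, pH 5.5 (NaOH), 0 °C → rt
Reagents that add atoms: none
Why: Two successive Malaprade cleavages (C2–C3, then C3–C4 after loss of the glyoxylate ester) leave C5 of the sugar untouched as the S aldehyde; it is used at once to avoid racemisation.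

Step 9
Reactants: 10 L-glyceraldehyde acetonide; 11 methyl acrylate
Product: 12 methyl 2-{[(4S)-2,2-dimethyl-1,3-dioxolan-4-yl](hydroxy)methyl}prop-2-enoate (both carbinol epimers)
Conditions: DABCO (0.5 equiv), dioxane/H2O (1:1), rt, 3–5 d
Reagents that add atoms: none
Why: Morita–Baylis–Hillman reaction of an activated α-alkoxy aldehyde; the new carbinol centre is irrelevant because it becomes sp2 in step 10.

Step 10
Reactants: 12 Morita–Baylis–Hillman adduct
Product: 13 methyl (2Z)-2-(bromomethyl)-3-[(4R)-2,2-dimethyl-1,3-dioxolan-4-yl]prop-2-enoate (fragment B)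
Conditions: NBS, Me2S, CH2Cl2, 0 °C → rt
Reagents that add atoms: N-bromosuccinimide, BrN1C(=O)CCC1=O
Why: Corey–Kim-type activation of the alcohol followed by SN2' attack of bromide gives the thermodynamically preferred (Z)-2-(bromomethyl)alk-2-enoate from both epimers under neutral conditions that spare the acetonide (the descriptor changes to 4R by priority only).

## Fragment C

Step 11
Reactants: 14 angelic acid
Product: 15 (2Z)-2-methylbut-2-en-1-ol
Conditions: LiAlH4, Et2O, 0 °C
Reagents that add atoms: none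
Why: Hydride reduction of the carboxylic acid gives the allylic alcohol without conjugate reduction or Z/E isomerisation.

Step 12
Reactants: 15 angelyl alcohol
Product: 16 [(2S,3R)-2,3-dimethyloxiran-2-yl]methanol
Conditions: Ti(OiPr)4 (10 mol %), L-(+)-diethyl tartrate (12 mol %), t-BuOOH, 4 Å molecular sieves, CH2Cl2, −20 °C
Reagents that add atoms: tert-butyl hydroperoxide, CC(C)(C)OO
Why: Sharpless asymmetric epoxidation with L-(+)-tartrate delivers oxygen to the face that gives the 2S epoxy alcohol (the same sense that gives 2S,3S epoxides from E-allylic alcohols), and syn addition keeps the two methyl groups trans.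

Step 13
Reactants: 16 epoxy alcohol
Product: 17 (2R,3R)-2,3-dimethyloxirane-2-carboxylic acid (fragment C)
Conditions: RuCl3·xH2O (2 mol %), NaIO4, CCl4/MeCN/H2O, rt
Reagents that add atoms: water, O; sodium periodate, [Na+].[O-]I(=O)(=O)=O (terminal oxidant that regenerates RuO4)
Why: Sharpless RuO4-catalysed oxidation takes the primary alcohol to the acid without touching the epoxide; C2 changes from S to R by priority only.

## Fragment union and endgame

Step 14
Reactants: 6 (2E,6Z)-7-iodo-3-methylocta-2,6-dienal; 13 methyl (2Z)-2-(bromomethyl)-3-[(4R)-2,2-dimethyl-1,3-dioxolan-4-yl]prop-2-enoate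
Product: 20 (4S,5S)-4-[(4R)-2,2-dimethyl-1,3-dioxolan-4-yl]-5-[(1E,5Z)-6-iodo-2-methylhepta-1,5-dien-1-yl]-3-methylideneoxolan-2-one (cis-lactone), via allylindium dibromide 18 (not isolated), via hydroxy ester 19 (not isolated)
Conditions: In powder (1.5 equiv), THF/H2O (1:1), rt; extractive work-up; then p-TsOH·H2O (5 mol %), CH2Cl2, 0 °C → rt
Reagents that add atoms: none
Why: In the indium Barbier allylation the (Z)-allylindium adds 1,2 to the enal through its γ-carbon in a chair Zimmerman–Traxler transition state with the dioxolanyl group axial, giving the 6,7-syn adduct (hence the cis-lactone, C6 S), while A(1,3) strain holds C8–H in the alkene plane so that the aldehyde bonds to C7 anti to the dioxolane C–O bond (C7 S); acid then lactonises onto the only free hydroxyl.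

Step 15
Reactants: 20 cis-lactone acetonide
Product: 21 (4R,5S)-4-[(1R)-1,2-dihydroxyethyl]-5-[(1E,5Z)-6-iodo-2-methylhepta-1,5-dien-1-yl]-3-methylideneoxolan-2-one
Conditions: AcOH/H2O (4:1), 40 °C
Reagents that add atoms: none
Why: Mild acid hydrolysis removes the terminal acetonide; the allylic lactone and the alkenyl iodide survive and translactonisation to O8 is slow at this acidity (descriptor change at the ring carbon is by priority only).

Step 16
Reactants: 21 diol
Product: 22 (4S,5S)-4-[(1R)-1,2-bis(triethylsilyloxy)ethyl]-5-[(1E,5Z)-6-iodo-2-methylhepta-1,5-dien-1-yl]-3-methylideneoxolan-2-one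
Conditions: Et3SiOTf (2.5 equiv), 2,6-lutidine, CH2Cl2, −78 °C
Reagents that add atoms: triethylsilyl triflate, CC[Si](CC)(CC)OS(=O)(=O)C(F)(F)F
Why: Fast bis-silylation at low temperature with a hindered non-nucleophilic base avoids oxa-Michael addition to the methylene lactone and translactonisation.

Step 17
Reactants: 22 bis-TES ether
Product: 23 (2R)-2-{(2S,3S)-2-[(1E,5Z)-6-iodo-2-methylhepta-1,5-dien-1-yl]-4-methylidene-5-oxooxolan-3-yl}-2-(triethylsilyloxy)acetaldehyde
Conditions: (COCl)2, DMSO, CH2Cl2, −78 → −40 °C; then Et3N, −78 → 0 °C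
Reagents that add atoms: none
Why: Under Swern conditions a primary triethylsilyl ether is converted directly into the aldehyde while the secondary one is retained, so C9 is unmasked in one operation with C8 still protected.

Step 18
Reactants: 23 seco iodo-aldehyde
Product: 25 (3aS,4R,5R,6Z,10E,11aS)-5-hydroxy-6,10-dimethyl-3-methylidene-4-(triethylsilyloxy)-3a,4,5,8,9,11a-hexahydrocyclodeca[b]furan-2(3H)-one, via alkenylchromium dichloride 24 (not isolated)
Conditions: CrCl2 (10 equiv), NiCl2 (2 mol %), degassed DMF/THF (3:1), rt, 23 added by syringe pump (final 0.002 M)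
Reagents that add atoms: none
Why: In the Nozaki–Hiyama–Kishi macrocyclisation the alkenylchromium formed with retention of the Z geometry adds only to the aldehyde (lactone, enoate and silyl ether are inert) and high dilution favours ring closure; C9 is set by substrate control from the C8 silyloxy centre within the cyclic transition state, the 8,9-syn (9R) carbinol being the one required.

Step 19
Reactants: 25 macrocyclic alcohol
Product: 26 (3aS,4R,5R,6Z,10E,11aS)-5-(tert-butyldimethylsilyloxy)-6,10-dimethyl-3-methylidene-4-(triethylsilyloxy)-3a,4,5,8,9,11a-hexahydrocyclodeca[b]furan-2(3H)-one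
Conditions: t-BuMe2SiOTf, 2,6-lutidine, CH2Cl2, −78 → 0 °C
Reagents that add atoms: tert-butyldimethylsilyl triflate, CC(C)(C)[Si](C)(C)OS(=O)(=O)C(F)(F)F
Why: Silyl triflate silylation protects the hindered allylic C9 hydroxyl with a group more robust than the C8 triethylsilyl ether.

Step 20
Reactants: 26 mixed bis-silyl ether
Product: 27 (3aR,4R,5R,6Z,10E,11aS)-5-(tert-butyldimethylsilyloxy)-4-hydroxy-6,10-dimethyl-3-methylidene-3a,4,5,8,9,11a-hexahydrocyclodeca[b]furan-2(3H)-one
Conditions: PPTS (cat.), MeOH/CH2Cl2 (1:3), 0 °C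
Reagents that add atoms: none
Why: Acid-catalysed methanolysis removes the triethylsilyl ether much faster than the tert-butyldimethylsilyl ether, freeing only O8 under conditions too mild for transannular cyclisation of the 1,5-diene (descriptor change at C3a is by priority only).

Step 21
Reactants: 27 C8 alcohol; 17 (2R,3R)-2,3-dimethyloxirane-2-carboxylic acid
Product: 29 (3aS,4R,5R,6Z,10E,11aS)-5-(tert-butyldimethylsilyloxy)-6,10-dimethyl-3-methylidene-2-oxo-2,3,3a,4,5,8,9,11a-octahydrocyclodeca[b]furan-4-yl (2R,3R)-2,3-dimethyloxirane-2-carboxylate, via mixed anhydride 28 (not isolated)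
Conditions: 17, 2,4,6-trichlorobenzoyl chloride, Et3N, toluene, rt; then 27, DMAP, toluene, rt
Reagents that add atoms: none
Why: Yamaguchi esterification through the mixed anhydride and the acylpyridinium ion acylates the hindered secondary alcohol with retention at C8 and without touching the epoxide.

Step 22
Reactants: 29 silyl-protected ester
Product: 30 (3aS,4R,5R,6Z,10E,11aS)-5-hydroxy-6,10-dimethyl-3-methylidene-2-oxo-2,3,3a,4,5,8,9,11a-octahydrocyclodeca[b]furan-4-yl (2R,3R)-2,3-dimethyloxirane-2-carboxylate (CNP0318223.2)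
Conditions: HF·pyridine, pyridine, THF, 0 °C → rt
Reagents that add atoms: none
Why: Buffered fluoride desilylation frees the C9 hydroxyl under weakly acidic conditions that suppress O8→O9 acyl migration and leave the glycidic ester and the methylene lactone intact.

## Compound list

1 | geranyl acetate, (2E)-3,7-dimethylocta-2,6-dien-1-yl acetate | CC(C)=CCC/C(C)=C/COC(C)=O | starting material
2 | (2E)-5-(3,3-dimethyloxiran-2-yl)-3-methylpent-2-en-1-yl acetate (racemic) | CC1(C)OC1CC/C(C)=C/COC(C)=O | intermediate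
3 | (2E)-3-methyl-6-oxohex-2-en-1-yl acetate | O=CCC/C(C)=C/COC(C)=O | intermediate
4 | (2E,6Z)-7-iodo-3-methylocta-2,6-dien-1-yl acetate | C/C(I)=C/CC/C(C)=C/COC(C)=O | intermediate
5 | (2E,6Z)-7-iodo-3-methylocta-2,6-dien-1-ol | C/C(I)=C/CC/C(C)=C/CO | intermediate
6 | (2E,6Z)-7-iodo-3-methylocta-2,6-dienal (fragment A) | C/C(I)=C/CC/C(C)=C/C=O | intermediate
7 | L-ascorbic acid | OC[C@H](O)[C@H]1OC(=O)C(O)=C1O | starting material
8 | L-gulono-1,4-lactone | O=C1[C@@H](O)[C@@H](O)[C@H](O1)[C@@H](O)CO | intermediate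
9 | 5,6-O-isopropylidene-L-gulono-1,4-lactone | O=C1[C@@H](O)[C@@H](O)[C@H](O1)[C@@H]2COC(C)(C)O2 | intermediate
10 | (4S)-2,2-dimethyl-1,3-dioxolane-4-carbaldehyde (L-glyceraldehyde acetonide) | O=C[C@@H]1COC(C)(C)O1 | intermediate
11 | methyl acrylate | C=CC(=O)OC | starting material
12 | methyl 2-{[(4S)-2,2-dimethyl-1,3-dioxolan-4-yl](hydroxy)methyl}prop-2-enoate (both carbinol epimers) | C=C(C(=O)OC)C(O)[C@@H]1COC(C)(C)O1 | intermediate
13 | methyl (2Z)-2-(bromomethyl)-3-[(4R)-2,2-dimethyl-1,3-dioxolan-4-yl]prop-2-enoate (fragment B) | BrC/C(=C\[C@@H]1COC(C)(C)O1)C(=O)OC | intermediate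
14 | angelic acid, (2Z)-2-methylbut-2-enoic acid | C/C=C(/C)C(=O)O | starting material
15 | (2Z)-2-methylbut-2-en-1-ol | C/C=C(/C)CO | intermediate
16 | [(2S,3R)-2,3-dimethyloxiran-2-yl]methanol | OC[C@]1(C)O[C@@H]1C | intermediate
17 | (2R,3R)-2,3-dimethyloxirane-2-carboxylic acid (fragment C) | OC(=O)[C@]1(C)O[C@@H]1C | intermediate
18 | allylindium dibromide derived from 13 (nominal formula of the allylindium reagent) | Br[In](Br)C/C(=C\[C@@H]1COC(C)(C)O1)C(=O)OC | intermediate
19 | methyl (3S,4S,5E,9Z)-3-[(4R)-2,2-dimethyl-1,3-dioxolan-4-yl]-4-hydroxy-10-iodo-6-methyl-2-methylideneundeca-5,9-dienoate | C=C(C(=O)OC)[C@H]([C@@H]1COC(C)(C)O1)[C@@H](O)/C=C(\C)CC/C=C(/C)I | intermediate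
20 | (4S,5S)-4-[(4R)-2,2-dimethyl-1,3-dioxolan-4-yl]-5-[(1E,5Z)-6-iodo-2-methylhepta-1,5-dien-1-yl]-3-methylideneoxolan-2-one | C=C1C(=O)O[C@@H](/C=C(\C)CC/C=C(/C)I)[C@H]1[C@@H]2COC(C)(C)O2 | intermediate
21 | (4R,5S)-4-[(1R)-1,2-dihydroxyethyl]-5-[(1E,5Z)-6-iodo-2-methylhepta-1,5-dien-1-yl]-3-methylideneoxolan-2-one | C=C1C(=O)O[C@@H](/C=C(\C)CC/C=C(/C)I)[C@H]1[C@@H](O)CO | intermediate
22 | (4S,5S)-4-[(1R)-1,2-bis(triethylsilyloxy)ethyl]-5-[(1E,5Z)-6-iodo-2-methylhepta-1,5-dien-1-yl]-3-methylideneoxolan-2-one | C=C1C(=O)O[C@@H](/C=C(\C)CC/C=C(/C)I)[C@H]1[C@@H](O[Si](CC)(CC)CC)CO[Si](CC)(CC)CC | intermediate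
23 | (2R)-2-{(2S,3S)-2-[(1E,5Z)-6-iodo-2-methylhepta-1,5-dien-1-yl]-4-methylidene-5-oxooxolan-3-yl}-2-(triethylsilyloxy)acetaldehyde | C=C1C(=O)O[C@@H](/C=C(\C)CC/C=C(/C)I)[C@H]1[C@@H](O[Si](CC)(CC)CC)C=O | intermediate
24 | alkenylchromium dichloride derived from 23 (CrCl2 in place of iodine, Z geometry retained) | C=C1C(=O)O[C@@H](/C=C(\C)CC/C=C(/C)[Cr](Cl)Cl)[C@H]1[C@@H](O[Si](CC)(CC)CC)C=O | intermediate
25 | (3aS,4R,5R,6Z,10E,11aS)-5-hydroxy-6,10-dimethyl-3-methylidene-4-(triethylsilyloxy)-3a,4,5,8,9,11a-hexahydrocyclodeca[b]furan-2(3H)-one | C=C1C(=O)O[C@H]2/C=C(\C)CC/C=C(/C)[C@@H](O)[C@H](O[Si](CC)(CC)CC)[C@@H]12 | intermediate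
26 | (3aS,4R,5R,6Z,10E,11aS)-5-(tert-butyldimethylsilyloxy)-6,10-dimethyl-3-methylidene-4-(triethylsilyloxy)-3a,4,5,8,9,11a-hexahydrocyclodeca[b]furan-2(3H)-one | C=C1C(=O)O[C@H]2/C=C(\C)CC/C=C(/C)[C@@H](O[Si](C)(C)C(C)(C)C)[C@H](O[Si](CC)(CC)CC)[C@@H]12 | intermediate
27 | (3aR,4R,5R,6Z,10E,11aS)-5-(tert-butyldimethylsilyloxy)-4-hydroxy-6,10-dimethyl-3-methylidene-3a,4,5,8,9,11a-hexahydrocyclodeca[b]furan-2(3H)-one | C=C1C(=O)O[C@H]2/C=C(\C)CC/C=C(/C)[C@@H](O[Si](C)(C)C(C)(C)C)[C@H](O)[C@@H]12 | intermediate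
28 | (2R,3R)-2,3-dimethyloxirane-2-carboxylic 2,4,6-trichlorobenzoic anhydride | O=C(OC(=O)c1c(Cl)cc(Cl)cc1Cl)[C@]2(C)O[C@@H]2C | intermediate
29 | (3aS,4R,5R,6Z,10E,11aS)-5-(tert-butyldimethylsilyloxy)-6,10-dimethyl-3-methylidene-2-oxo-2,3,3a,4,5,8,9,11a-octahydrocyclodeca[b]furan-4-yl (2R,3R)-2,3-dimethyloxirane-2-carboxylate | C=C1C(=O)O[C@H]2/C=C(\C)CC/C=C(/C)[C@@H](O[Si](C)(C)C(C)(C)C)[C@H](OC(=O)[C@]3(C)O[C@@H]3C)[C@@H]12 | intermediate
30 | (3aS,4R,5R,6Z,10E,11aS)-5-hydroxy-6,10-dimethyl-3-methylidene-2-oxo-2,3,3a,4,5,8,9,11a-octahydrocyclodeca[b]furan-4-yl (2R,3R)-2,3-dimethyloxirane-2-carboxylate | C=C1C(=O)O[C@H]2/C=C(\C)CC/C=C(/C)[C@@H](O)[C@H](OC(=O)[C@]3(C)O[C@@H]3C)[C@@H]12 | target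

## Step count and risks

Total step count: 22.
Longest linear sequence: 14 steps (steps 1–5, then 14–22; the branch through steps 6–10 is equally long; the acid branch contributes 3 + 2).

Steps most likely to fail:

**Step 14** (facial selectivity of the Barbier addition relative to C8, possible elimination of the γ-alkoxy allylindium). The fallback sets out from 12. Acetylation (Ac2O, pyridine, DMAP) gives the Morita–Baylis–Hillman acetate F1. CuCl/LiCl/KOAc-catalysed SN2' borylation with bis(pinacolato)diboron in DMF converts it into the (Z)-allylboronate F2. F2 is added to enal 6 under chiral phosphoric acid catalysis ((R)-TRIP, toluene, 0 °C → rt; the mirror-image acid if the sense is mismatched). The closed boron chair transition state keeps the 6,7-syn relationship while the catalyst, not C8, selects the face. Hydrolytic work-up gives hydroxy ester 19, where the route is rejoined.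

**Step 18** (oligomerisation in the ten-membered ring closure and uncertain C9 configuration, since an acyclic Felkin model would favour the 8,9-anti epimer). The fallback sets out from 23. If the ring closure delivers mainly the C9 epimer F3, it is oxidised with Dess–Martin periodinane (NaHCO3, CH2Cl2) to the macrocyclic enone F4. Luche reduction (NaBH4, CeCl3·7H2O, MeOH, −78 °C) then adds hydride in the Felkin–Anh sense, anti to the C8–OSiEt3 bond, which for an α-silyloxy ketone gives the 8,9-syn alcohol. The route is rejoined at 25.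

**Step 21** (acylation of the hindered C8 hydroxyl, flanked by the C9 silyl ether and the lactone, with a quaternary acid; competing translactonisation). The fallback sets out from diol 21. The primary hydroxyl is silylated (t-BuMe2SiCl, imidazole, CH2Cl2, 0 °C) to the mono-silyl ether F5. The still unhindered acyclic C8 hydroxyl is esterified with 17 under the same Yamaguchi conditions to epoxyangelate F6. The primary silyl group is removed (HF·pyridine, pyridine, THF, 0 °C) to alcohol F7, which is oxidised (Dess–Martin periodinane, NaHCO3) to acyloxy aldehyde F8. The same CrCl2/NiCl2 macrocyclisation at high dilution then gives the target directly, and the route is rejoined at 30. The cost is exposure of the glycidic ester to CrCl2, which is why this order is held in reserve.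

Further compounds
F1 | step 14 | methyl 2-{acetoxy[(4S)-2,2-dimethyl-1,3-dioxolan-4-yl]methyl}prop-2-enoate | C=C(C(=O)OC)C(OC(C)=O)[C@@H]1COC(C)(C)O1
F2 | step 14 | methyl (2E)-3-[(4R)-2,2-dimethyl-1,3-dioxolan-4-yl]-2-[(4,4,5,5-tetramethyl-1,3,2-dioxaborolan-2-yl)methyl]prop-2-enoate | CC1(C)OB(C/C(=C\[C@@H]2COC(C)(C)O2)C(=O)OC)OC1(C)C
F3 | step 18 | (3aS,4R,5S,6Z,10E,11aS)-5-hydroxy-6,10-dimethyl-3-methylidene-4-(triethylsilyloxy)-3a,4,5,8,9,11a-hexahydrocyclodeca[b]furan-2(3H)-one (C9 epimer of 25) | C=C1C(=O)O[C@H]2/C=C(\C)CC/C=C(/C)[C@H](O)[C@H](O[Si](CC)(CC)CC)[C@@H]12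
F4 | step 18 | (3aS,4R,6Z,10E,11aS)-6,10-dimethyl-3-methylidene-4-(triethylsilyloxy)-3a,8,9,11a-tetrahydrocyclodeca[b]furan-2,5(3H,4H)-dione | C=C1C(=O)O[C@H]2/C=C(\C)CC/C=C(/C)C(=O)[C@H](O[Si](CC)(CC)CC)[C@@H]12
F5 | step 21 | (4R,5S)-4-[(1R)-2-(tert-butyldimethylsilyloxy)-1-hydroxyethyl]-5-[(1E,5Z)-6-iodo-2-methylhepta-1,5-dien-1-yl]-3-methylideneoxolan-2-one | C=C1C(=O)O[C@@H](/C=C(\C)CC/C=C(/C)I)[C@H]1[C@@H](O)CO[Si](C)(C)C(C)(C)C
F6 | step 21 | (1R)-2-(tert-butyldimethylsilyloxy)-1-{(2S,3S)-2-[(1E,5Z)-6-iodo-2-methylhepta-1,5-dien-1-yl]-4-methylidene-5-oxooxolan-3-yl}ethyl (2R,3R)-2,3-dimethyloxirane-2-carboxylate | C=C1C(=O)O[C@@H](/C=C(\C)CC/C=C(/C)I)[C@H]1[C@@H](OC(=O)[C@]2(C)O[C@@H]2C)CO[Si](C)(C)C(C)(C)C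
F7 | step 21 | (1R)-2-hydroxy-1-{(2S,3S)-2-[(1E,5Z)-6-iodo-2-methylhepta-1,5-dien-1-yl]-4-methylidene-5-oxooxolan-3-yl}ethyl (2R,3R)-2,3-dimethyloxirane-2-carboxylate | C=C1C(=O)O[C@@H](/C=C(\C)CC/C=C(/C)I)[C@H]1[C@@H](OC(=O)[C@]2(C)O[C@@H]2C)CO
F8 | step 21 | (1R)-1-{(2S,3S)-2-[(1E,5Z)-6-iodo-2-methylhepta-1,5-dien-1-yl]-4-methylidene-5-oxooxolan-3-yl}-2-oxoethyl (2R,3R)-2,3-dimethyloxirane-2-carboxylate | C=C1C(=O)O[C@@H](/C=C(\C)CC/C=C(/C)I)[C@H]1[C@@H](OC(=O)[C@]2(C)O[C@@H]2C)C=O
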